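## Retrosynthetic overview

1. The last step frees the two phenols; before it, the complete 1,5‑dihydroxy‑3,7‑dioxabicyclo[3.3.0]octane core carries aryl tosylates.
2. Both tetrahydrofuran rings are cut at C2–O3 and C6–O7: a C2‑symmetric bis(2,3‑epoxy alcohol) closes twice by 5‑endo attack of each CH2OH on the benzylic epoxide carbon of the other half. This inverts the benzylic carbons and turns the epoxide oxygens into the bridgehead OH groups; ring A forms first, ring B second, in one operation.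
3. The bis‑epoxide comes from an (E,E)‑2,3‑bis(arylidene)butane‑1,4‑diol by double Sharpless epoxidation, which sets all four stereocentres.
4. The diene diol comes from diethyl (E,E)‑2,3‑bis(arylidene)succinate by a benzyl‑to‑tosyl swap on the phenols and ester reduction.
5. The key C–C bonds C1–C2 and C5–C6 are made by two successive Stobbe (aldol) condensations of O‑benzylvanillin with diethyl succinate.

Atom labels follow the 3,7‑dioxabicyclo[3.3.0]octane numbering of the target: C1/C5 bridgeheads (OH), C2/C6 benzylic, C4/C8 methylene; the target is (1S,2R,5S,6R).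

Assumption: where one reagent makes the same change at both equivalent ends of a C2‑symmetric compound, this is written as one step and the half‑reacted species is not numbered; the singly cyclised epoxide of step 9 is numbered because it is a constitutionally different stage of the cascade.

## Route

Step 1
Reactants: 1 4‑(benzyloxy)‑3‑methoxybenzaldehyde; 2 diethyl succinate
Product: 4 (E)‑4‑[4‑(benzyloxy)‑3‑methoxyphenyl]‑3‑(ethoxycarbonyl)but‑3‑enoic acid, via paraconic ester 3 (not isolated)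
Conditions: KOt‑Bu (1.2 equiv), t‑BuOH, reflux, 2 h; then aq. HCl
Reagents that add atoms: none
Why: Stobbe condensation (intermolecular aldol addition of the succinate enolate to the aldehyde, lactonisation, E1cB ring opening) is driven by carboxylate formation and gives the (E)‑half‑ester with the aryl group trans to the ester.

Step 2
Reactants: 4 (E)‑half‑ester
Product: 5 diethyl (E)‑2‑[4‑(benzyloxy)‑3‑methoxybenzylidene]succinate
Conditions: EtI, K2CO3, DMF, rt
Reagents that add atoms: iodoethane, CCI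
Why: SN2 O‑alkylation of the carboxylate under mild base leaves the alkene geometry and the benzyl ether untouched.

Step 3
Reactants: 5 diethyl (E)‑arylidenesuccinate; 1 4‑(benzyloxy)‑3‑methoxybenzaldehyde
Product: 7 (2E,3E)‑2,3‑bis[4‑(benzyloxy)‑3‑methoxybenzylidene]succinic acid monoethyl ester, via arylidene paraconic ester 6 (not isolated)
Conditions: NaOEt (1.5 equiv), EtOH, reflux, 8 h; then aq. HCl
Reagents that add atoms: none
Why: A second Stobbe condensation (aldol at the remaining CH2, lactonisation onto the conjugated ester, E1cB opening) gives the (E,E)‑diene, the usual geometry of bis(arylidene)succinates, with each aryl trans to its carboxyl.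

Step 4
Reactants: 7 (E,E)‑half‑ester
Product: 8 diethyl (2E,3E)‑2,3‑bis[4‑(benzyloxy)‑3‑methoxybenzylidene]succinate
Conditions: EtI, K2CO3, DMF, rt; recrystallise
Reagents that add atoms: iodoethane, CCI
Why: SN2 esterification as in step 2; crystallisation of the symmetric diester removes any (E,Z) isomer.

Step 5
Reactants: 8 (E,E)‑diester
Product: 9 diethyl (2E,3E)‑2,3‑bis(4‑hydroxy‑3‑methoxybenzylidene)succinate
Conditions: BCl3 (4 equiv), C6HMe5 (6 equiv), CH2Cl2, −78 °C, 1 h; MeOH quench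
Reagents that add atoms: none
Why: Lewis‑acid cleavage of aryl benzyl ethers with pentamethylbenzene as benzyl‑cation scavenger works at −78 °C without touching enoates, aryl methyl ethers or the diene, which hydrogenolysis would reduce.

Step 6
Reactants: 9 bis‑phenol diester
Product: 10 diethyl (2E,3E)‑2,3‑bis[3‑methoxy‑4‑(tosyloxy)benzylidene]succinate
Conditions: TsCl (2.4 equiv), Et3N, DMAP (cat.), CH2Cl2, 0 °C to rt
Reagents that add atoms: p‑toluenesulfonyl chloride, Cc1ccc(cc1)S(=O)(=O)Cl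
Why: Phenol sulfonylation installs a group that survives hydride, Ti and acid and makes the aryl ring electron‑poor, so the later benzylic epoxide opening runs as SN2 and not through a benzylic cation.

Step 7
Reactants: 10 bis‑tosylate diester
Product: 11 (2E,3E)‑2,3‑bis[3‑methoxy‑4‑(tosyloxy)benzylidene]butane‑1,4‑diol
Conditions: i‑Bu2AlH (6 equiv), CH2Cl2, −78 to −30 °C; aq. potassium sodium tartrate
Reagents that add atoms: none
Why: DIBAL‑H 1,2‑reduction of conjugated esters gives the allylic alcohols with retained alkene geometry, and aryl sulfonates are inert to it at low temperature.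

Step 8
Reactants: 11 (E,E)‑diene diol
Product: 12 [(2S,2'S,3S,3'S)‑3,3'‑bis[3‑methoxy‑4‑(tosyloxy)phenyl]‑[2,2'‑bioxirane]‑2,2'‑diyl]dimethanol
Conditions: Ti(OiPr)4 (0.3 equiv), L‑(+)‑diethyl tartrate (0.36 equiv), t‑BuOOH (4 equiv, anhydrous), 4 Å MS, CH2Cl2, −20 °C, 24–48 h
Reagents that add atoms: tert‑butyl hydroperoxide, CC(C)(C)OO
Why: Sharpless asymmetric epoxidation at both allylic alcohols adds oxygen syn to each (E)‑alkene under reagent control, L‑(+)‑tartrate giving the (2S,3S)‑epoxy alcohol from (E)‑2‑substituted 3‑aryl allylic alcohols; this fixes C1/C5 as S for good and C2/C6 as S for later inversion, and the C2‑symmetric product is separable from the minor meso‑type diastereomer.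

Step 9
Reactants: 12 bis(epoxy alcohol)
Product: 14 (1S,2R,5S,6R)‑2,6‑bis[3‑methoxy‑4‑(tosyloxy)phenyl]‑3,7‑dioxabicyclo[3.3.0]octane‑1,5‑diol, via singly cyclised spiro‑epoxide 13 (not isolated)
Conditions: (+)‑10‑camphorsulfonic acid (0.2 equiv), CH2Cl2, 0 °C to rt
Reagents that add atoms: none
Why: In a twofold acid‑catalysed 5‑endo epoxide‑opening etherification, each primary OH attacks the benzylic carbon of the epoxide on the other half by intramolecular SN2 (four‑membered alternatives are disfavoured), inverting C2 and C6 to R and leaving the epoxide oxygens as the cis bridgehead hydroxyls of ring A and then ring B.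

Step 10
Reactants: 14 prinsepiol bis‑tosylate
Product: 15 prinsepiol, (1S,2R,5S,6R)‑2,6‑bis(4‑hydroxy‑3‑methoxyphenyl)‑3,7‑dioxabicyclo[3.3.0]octane‑1,5‑diol
Conditions: KOH (8 equiv), MeOH/THF/H2O, 60 °C; then aq. HCl to pH 5
Reagents that add atoms: none
Why: Hydroxide attacks sulfur of the aryl sulfonates (sulfonate ester hydrolysis) and frees both phenols without touching any stereocentre, avoiding hydrogenolysis conditions that would cleave the benzylic C–O bonds.

## Compound list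

1 | 4‑(benzyloxy)‑3‑methoxybenzaldehyde (O‑benzylvanillin) | O=Cc1ccc(OCc2ccccc2)c(OC)c1 | starting material
2 | diethyl succinate | CCOC(=O)CCC(=O)OCC | starting material
3 | ethyl 2‑[4‑(benzyloxy)‑3‑methoxyphenyl]‑5‑oxotetrahydrofuran‑3‑carboxylate (racemic, cis/trans mixture) | CCOC(=O)C1CC(=O)OC1c1ccc(OCc2ccccc2)c(OC)c1 | intermediate
4 | (E)‑4‑[4‑(benzyloxy)‑3‑methoxyphenyl]‑3‑(ethoxycarbonyl)but‑3‑enoic acid | CCOC(=O)/C(CC(=O)O)=C/c1ccc(OCc2ccccc2)c(OC)c1 | intermediate
5 | diethyl (E)‑2‑[4‑(benzyloxy)‑3‑methoxybenzylidene]succinate | CCOC(=O)/C(CC(=O)OCC)=C/c1ccc(OCc2ccccc2)c(OC)c1 | intermediate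
6 | ethyl (4E)‑2‑[4‑(benzyloxy)‑3‑methoxyphenyl]‑4‑[4‑(benzyloxy)‑3‑methoxybenzylidene]‑5‑oxotetrahydrofuran‑3‑carboxylate (racemic, diastereomer mixture) | CCOC(=O)C1C(c2ccc(OCc3ccccc3)c(OC)c2)OC(=O)/C1=C/c1ccc(OCc2ccccc2)c(OC)c1 | intermediate
7 | (2E,3E)‑2,3‑bis[4‑(benzyloxy)‑3‑methoxybenzylidene]succinic acid monoethyl ester | COc1cc(\C=C(C(=O)OCC)/C(C(=O)O)=C\c2ccc(OCc3ccccc3)c(OC)c2)ccc1OCc1ccccc1 | intermediate
8 | diethyl (2E,3E)‑2,3‑bis[4‑(benzyloxy)‑3‑methoxybenzylidene]succinate | COc1cc(\C=C(C(=O)OCC)/C(C(=O)OCC)=C\c2ccc(OCc3ccccc3)c(OC)c2)ccc1OCc1ccccc1 | intermediate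
9 | diethyl (2E,3E)‑2,3‑bis(4‑hydroxy‑3‑methoxybenzylidene)succinate | COc1cc(\C=C(C(=O)OCC)/C(C(=O)OCC)=C\c2ccc(O)c(OC)c2)ccc1O | intermediate
10 | diethyl (2E,3E)‑2,3‑bis[3‑methoxy‑4‑(tosyloxy)benzylidene]succinate | COc1cc(\C=C(C(=O)OCC)/C(C(=O)OCC)=C\c2ccc(OS(=O)(=O)c3ccc(C)cc3)c(OC)c2)ccc1OS(=O)(=O)c1ccc(C)cc1 | intermediate
11 | (2E,3E)‑2,3‑bis[3‑methoxy‑4‑(tosyloxy)benzylidene]butane‑1,4‑diol | COc1cc(\C=C(CO)/C(CO)=C\c2ccc(OS(=O)(=O)c3ccc(C)cc3)c(OC)c2)ccc1OS(=O)(=O)c1ccc(C)cc1 | intermediate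
12 | [(2S,2'S,3S,3'S)‑3,3'‑bis[3‑methoxy‑4‑(tosyloxy)phenyl]‑[2,2'‑bioxirane]‑2,2'‑diyl]dimethanol | OC[C@@]1(O[C@H]1c2ccc(OS(=O)(=O)c3ccc(C)cc3)c(OC)c2)[C@@]4(CO)O[C@H]4c5ccc(OS(=O)(=O)c6ccc(C)cc6)c(OC)c5 | intermediate
13 | (2S,3S,6R,7S)‑7‑(hydroxymethyl)‑2,6‑bis[3‑methoxy‑4‑(tosyloxy)phenyl]‑1,5‑dioxaspiro[2.4]heptan‑7‑ol (ring A closed, second epoxide intact) | COc1cc([C@H]2OC[C@@]3(O[C@H]3c4ccc(OS(=O)(=O)c5ccc(C)cc5)c(OC)c4)[C@]2(O)CO)ccc1OS(=O)(=O)c1ccc(C)cc1 | intermediate
14 | (1S,2R,5S,6R)‑2,6‑bis[3‑methoxy‑4‑(tosyloxy)phenyl]‑3,7‑dioxabicyclo[3.3.0]octane‑1,5‑diol | COc1cc([C@H]2OC[C@]3(O)[C@@H](c4ccc(OS(=O)(=O)c5ccc(C)cc5)c(OC)c4)OC[C@]23O)ccc1OS(=O)(=O)c1ccc(C)cc1 | intermediate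
15 | prinsepiol, (1S,2R,5S,6R)‑2,6‑bis(4‑hydroxy‑3‑methoxyphenyl)‑3,7‑dioxabicyclo[3.3.0]octane‑1,5‑diol | COc1cc([C@H]2OC[C@]3(O)[C@@H](c4ccc(O)c(OC)c4)OC[C@]23O)ccc1O | target

## Step count and risks

Total steps: 10. Longest linear sequence: 10 steps (1 and 2 to 15).

**Step 3 (second Stobbe condensation).** The hindered diester 5 may give low conversion, self‑condensation or (E,Z) material. The fallback sets out from 1 and comes back at 8, replacing steps 1–4 by a C–C coupling that does not depend on enolate chemistry. Wittig olefination of 1 with Ph3P=C(Br)CO2Et in CH2Cl2 gives ethyl (Z)‑2‑bromo‑3‑[4‑(benzyloxy)‑3‑methoxyphenyl]acrylate F1, with aryl trans to the ester. Reductive homocoupling of this vinyl bromide (NiCl2(PPh3)2 10 mol%, Zn dust, Et4NI, THF, 50 °C; zerovalent nickel formed in the flask) joins the two α‑carbons with retention of geometry and gives 8.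

**Step 8 (double Sharpless epoxidation).** The 1,4‑diol may bind titanium too strongly, or the hindered, electron‑poor styrenes may react slowly; stoichiometric Ti(OiPr)4/tartrate is the first remedy. The fallback sets out from 11 and comes back at 12 and uses a non‑directed dioxirane epoxidation. Silylation (TBSCl, imidazole, DMF) gives (2E,3E)‑1,4‑bis(tert‑butyldimethylsilyloxy)‑2,3‑bis[3‑methoxy‑4‑(tosyloxy)benzylidene]butane F2. Shi epoxidation with the enantiomer of the fructose‑derived ketone (made from L‑sorbose), KHSO5 (as 2KHSO5·KHSO4·K2SO4), K2CO3 buffer, MeCN/dimethoxymethane/H2O, 0 °C, gives the (2S,2'S,3S,3'S)‑bis‑epoxide bis‑silyl ether F3. This catalyst enantiomer is chosen because the fructose‑derived ketone gives the (R,R) sense with trans‑β‑methylstyrene and cinnamyl silyl ethers. Bu4NF in THF at 0 °C removes the silyl groups and gives 12.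

**Step 9 (twofold 5‑endo cyclisation).** The acid may instead cause semipinacol rearrangement of the aryl epoxides or partial loss of stereospecificity at the benzylic carbons. The fallback sets out from 12 and comes back at 14; it opens the epoxides with an external nucleophile and closes the rings at the primary carbons. Ti(OiPr)4 (3 equiv) and PhCO2H in CH2Cl2 open both epoxides at the benzylic carbon with inversion to give (1R,2S,3S,4R)‑2,3‑dihydroxy‑2,3‑bis(hydroxymethyl)‑1,4‑bis[3‑methoxy‑4‑(tosyloxy)phenyl]butane‑1,4‑diyl dibenzoate F4. Selective mesylation of the two primary alcohols (MsCl, 2,4,6‑collidine, CH2Cl2, 0 °C) gives the corresponding bis(methanesulfonate) F5. K2CO3 in MeOH at rt removes the benzoates, and the freed benzylic alkoxides displace the primary mesylates (5‑exo‑tet, retention at C2/C6) to give 14.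

## Further compounds

F1 | step 3 | ethyl (Z)‑2‑bromo‑3‑[4‑(benzyloxy)‑3‑methoxyphenyl]acrylate | CCOC(=O)/C(Br)=C/c1ccc(OCc2ccccc2)c(OC)c1
F2 | step 8 | (2E,3E)‑1,4‑bis(tert‑butyldimethylsilyloxy)‑2,3‑bis[3‑methoxy‑4‑(tosyloxy)benzylidene]butane | COc1cc(\C=C(CO[Si](C)(C)C(C)(C)C)/C(CO[Si](C)(C)C(C)(C)C)=C\c2ccc(OS(=O)(=O)c3ccc(C)cc3)c(OC)c2)ccc1OS(=O)(=O)c1ccc(C)cc1
F3 | step 8 | (2S,2'S,3S,3'S)‑2,2'‑bis[(tert‑butyldimethylsilyloxy)methyl]‑3,3'‑bis[3‑methoxy‑4‑(tosyloxy)phenyl]‑2,2'‑bioxirane | CC(C)(C)[Si](C)(C)OC[C@@]1(O[C@H]1c2ccc(OS(=O)(=O)c3ccc(C)cc3)c(OC)c2)[C@@]4(CO[Si](C)(C)C(C)(C)C)O[C@H]4c5ccc(OS(=O)(=O)c6ccc(C)cc6)c(OC)c5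
F4 | step 9 | (1R,2S,3S,4R)‑2,3‑dihydroxy‑2,3‑bis(hydroxymethyl)‑1,4‑bis[3‑methoxy‑4‑(tosyloxy)phenyl]butane‑1,4‑diyl dibenzoate | COc1cc([C@@H](OC(=O)c2ccccc2)[C@@](O)(CO)[C@](O)(CO)[C@H](OC(=O)c2ccccc2)c2ccc(OS(=O)(=O)c3ccc(C)cc3)c(OC)c2)ccc1OS(=O)(=O)c1ccc(C)cc1
F5 | step 9 | (1R,2S,3S,4R)‑2,3‑dihydroxy‑2,3‑bis[(methylsulfonyloxy)methyl]‑1,4‑bis[3‑methoxy‑4‑(tosyloxy)phenyl]butane‑1,4‑diyl dibenzoate | COc1cc([C@@H](OC(=O)c2ccccc2)[C@@](O)(COS(C)(=O)=O)[C@](O)(COS(C)(=O)=O)[C@H](OC(=O)c2ccccc2)c2ccc(OS(=O)(=O)c3ccc(C)cc3)c(OC)c2)ccc1OS(=O)(=O)c1ccc(C)cc1
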